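**The comparison.** I decided to skip the curves and compare pseudo-first-order loss constants, ln(charge/reading)/time, taken at the second reading of each run. You asked for a quick number on the beta run, so here is the problem as it stood.

| flask | starting material | partner | time |
|---|---|---|---|
| delta | 0.500 M | 1.50 M |  |
| eta | 0.200 M | 1.20 M |  |
| alpha | 0.750 M | 1.50 M |  |
| zeta | 0.500 M | 2.20 M |  |
| beta | 2.50 M | 7.50 M | 6.0 min |

- delta run (time / min: [starting material] / M): 0.75: 0.384; 1.5: 0.290; 2.2: 0.241; 3.0: 0.183; 3.8: 0.138; 4.5: 0.116; 5.2: 0.099; 6.0: 0.079
- eta run (time / min: [starting material] / M): 0.75: 0.154; 1.5: 0.124; 2.2: 0.096; 3.0: 0.073; 3.8: 0.065; 4.5: 0.051; 5.2: 0.047; 6.0: 0.035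
- alpha run (time / min: [starting material] / M): 0.75: 0.571; 1.5: 0.446; 2.2: 0.359; 3.0: 0.274; 3.8: 0.219; 4.5: 0.178; 5.2: 0.151; 6.0: 0.130
- zeta run (time / min: [starting material] / M): 0.75: 0.361; 1.5: 0.258; 2.2: 0.198; 3.0: 0.146; 3.8: 0.109; 4.5: 0.088; 5.2: 0.066; 6.0: 0.056

(each reading ± 0.003 M)

1. apparent order in [starting material] of the starting rate, round the charge of the delta run (the rate where two percent of its starting material have turned into target) (one fixed amount of target, the same in the runs compared)
2. apparent order in [partner] of the starting rate, round the charge of the delta run (the rate where two percent of its starting material have turned into target)
3. starting material in the beta run at 6.0 min, as a share of the starting material charged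
4. which of these the readings show (the product binds the substrate / two substrates go astray together / the second partner is lost by itself / the substrate is lost by itself / the substrate pairs with itself)

- Overall: starting material + partner -> target.
- Constant volume, constant temperature.
- "The second partner" is partner.
- An order is taken over about fifteen percent of the charge, up and down.

**Two routes.** The alpha run gave 0.347 /min and the delta run 0.363 /min, at equal c(partner) but different c(starting material), so I took the order in c(starting material) as about one. The zeta run, with more partner, gave 0.441 /min. A straight line through delta and zeta had slope 0.111 /M/min and, at zero c(partner), a constant of 0.196 /min. I read that as the substrate lost by itself. The eta run read 0.319 /min, and the line gave 0.330 /min.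

**Partner share.** Near the charge, dividing the rate of the partner route by the total rate of loss cancelled c(starting material) but not c(partner), so I used the result for the start of a run. This gave the partner share, b·c(partner)/(a + b·c(partner)): 0.460 in delta and 0.555 in zeta. It is also the order of total loss in c(partner). Across delta and zeta that order read 0.508, while on my line target formation kept order one.

**Your forecast.** It said 0.97 and 0.5 for the orders, 4 % for beta, and the second partner is lost by itself, on this ground: “The decay therefore depends on time, not concentration”. We parted on the partner order and the diagnosis. At the beta charge my line gave 1.03 /min, but delta's constant over its later readings had slackened to 0.280 /min, less than at its start. So I did not run that constant out, and I kept your beta figure.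

**The flask.** Beta held 4.55 % at 6.0 min, with orders 1.0 and 1.0, and the answer was that the substrate is lost by itself. The fit with main steps alone gave 0.0347 % for beta.

    starting material + partner ⇌ target (0.1170 /M/min, 0.04842 /min)
    starting material → decomposed substrate (0.1890 /min)

The share 0.460 times delta's loss rate at the charge gave 0.0835 M/min of target, against a simulated 0.083 M/min. In zeta, the share 0.555 gave 0.122 M/min, against 0.12 M/min.

The readings stem from a simulated flask with made-up constants; scatter was added.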